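The quinone ring of the target (C1, C2, C3, C4, C4a, C8a) is an ene unit, C2=C3, held between two carbonyl carbons, C1 and C4, that hang on a symmetrical 5,8-dioxygenated benzo ring. The route cuts C1–C2 and C3–C4: a phthaloylcobalt metallacycle, made by inserting monovalent cobalt into the CO–CO bond of 3,6-diacetoxybenzocyclobutenedione, takes up the terminal alkyne of an enantiopure propargylic ester that already carries the complete side chain, and closes the quinone ring in one operation. Because the phthaloyl unit is C2v-symmetric, no regiochemical question arises. Mild methanolysis of the two aryl acetates then gives the target.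

Key step: step 8

Assumption: squaric acid dichloride 1 is treated as purchasable; it is otherwise one step from squaric acid (oxalyl chloride, cat. DMF).
Remark: in the SMILES of the cobalt complexes, donor–cobalt bonds are written with formal charges (donor +, cobalt −).

Step 1
Reactants: 1 3,4-dichlorocyclobut-3-ene-1,2-dione; 2 (1E,3E)-buta-1,3-diene-1,4-diyl diacetate
Product: 4 3,6-diacetoxybenzocyclobutene-1,2-dione, via Diels–Alder adduct 3 (not isolated)
Conditions: PhMe, 90 °C, sealed tube; then Et3N (2.5 equiv), CH2Cl2, 0 °C → rt
Reagents that add atoms: none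
Why: Diels–Alder reaction of a strained, doubly acyl-activated chloroalkene with an (E,E)-1,4-dioxygenated diene, followed by twofold dehydrochlorination of the kind that aromatises dichloroquinone and dichloromaleic anhydride adducts; aromatisation drives the loss of both HCl and erases the stereocentres of the adduct.

Step 2
Reactants: 4 3,6-diacetoxybenzocyclobutene-1,2-dione
Product: 6 chloro(dimethylglyoxime)(pyridine)(3,6-diacetoxyphthaloyl)cobalt, via bis(triphenylphosphine) phthaloylcobalt chloride 5 (not isolated)
Conditions: ClCo(PPh3)3 (1.05 equiv), PhCl, rt, Ar; then dimethylglyoxime (1.1 equiv), pyridine (3 equiv), rt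
Reagents that add atoms: ClCo(PPh3)3, Cl[Co-3]([P+](c1ccccc1)(c1ccccc1)c1ccccc1)([P+](c1ccccc1)(c1ccccc1)c1ccccc1)[P+](c1ccccc1)(c1ccccc1)c1ccccc1; dimethylglyoxime, O/N=C(C)/C(C)=N/O; pyridine, c1ccncc1
Why: Oxidative addition of monovalent cobalt into the strained CO–CO bond of the benzocyclobutenedione should give the five-membered diacyl metallacycle of trivalent cobalt, and ligand exchange of the phosphines for dimethylglyoxime and pyridine should give the air-stable octahedral complex that is the reactive form towards alkynes.

Step 3
Reactants: 7 4-methylpent-3-enoic acid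
Product: 9 N-methoxy-N,4-dimethylpent-3-enamide, via acyl imidazole 8 (not isolated)
Conditions: CDI (1.1 equiv), CH2Cl2, 0 °C → rt; then MeNH(OMe)·HCl (1.2 equiv), rt
Reagents that add atoms: N,O-dimethylhydroxylamine hydrochloride, CNOC.Cl
Why: Weinreb amide formation through the acyl imidazole runs under near-neutral conditions, which should keep the β,γ-alkene out of conjugation.

Step 4
Reactants: 9 N-methoxy-N,4-dimethylpent-3-enamide; 10 ethynyltrimethylsilane
Product: 13 6-methyl-1-(trimethylsilyl)hept-5-en-1-yn-3-one, via lithium acetylide 11 (not isolated), via tetrahedral adduct 12 (not isolated)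
Conditions: 10, n-BuLi, THF, −78 °C; then 9, −78 → −20 °C; inverse quench into cold 1 M aq. HCl
Reagents that add atoms: none
Why: Weinreb ketone synthesis, in which the N-methoxy chelate holds the tetrahedral adduct until the acidic quench so that the acetylide adds only once, and the acid also protonates the released amine so that it cannot add to the ynone.

Step 5
Reactants: 13 6-methyl-1-(trimethylsilyl)hept-5-en-1-yn-3-one
Product: 14 (3S)-6-methyl-1-(trimethylsilyl)hept-5-en-1-yn-3-ol
Conditions: Ru[(S,S)-TsDPEN](p-cymene) (16-electron amido complex, 1 mol %), iPrOH, 25 °C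
Reagents that add atoms: none
Why: Noyori asymmetric transfer hydrogenation of an alkynyl ketone, in which the alkynyl group takes the place of the aryl group of an aryl ketone in the six-membered metal–ligand bifunctional transition state, so the (S,S)-catalyst should deliver hydride to the face that gives the (S)-carbinol, while the base-free catalyst leaves the β,γ-alkene unconjugated.

Step 6
Reactants: 14 (3S)-6-methyl-1-(trimethylsilyl)hept-5-en-1-yn-3-ol
Product: 15 (3S)-6-methylhept-5-en-1-yn-3-ol
Conditions: K2CO3 (0.2 equiv), MeOH, 0 °C → rt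
Reagents that add atoms: none
Why: Protodesilylation of the alkynylsilane by methanolysis should cleave only the C(sp)–Si bond and leave the carbinol centre untouched.

Step 7
Reactants: 15 (3S)-6-methylhept-5-en-1-yn-3-ol; 16 3-methylbut-2-enoic acid
Product: 17 (3S)-6-methylhept-5-en-1-yn-3-yl 3-methylbut-2-enoate
Conditions: DCC (1.2 equiv), DMAP (0.1 equiv), CH2Cl2, 0 °C → rt
Reagents that add atoms: none
Why: Steglich esterification acylates the secondary propargylic alcohol without breaking the C–O bond of the stereocentre (retention) and avoids the vinylketene pathway by which an acid chloride with amine base could give the deconjugated ester.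

Step 8
Reactants: 6 chloro(dimethylglyoxime)(pyridine)(3,6-diacetoxyphthaloyl)cobalt; 17 (3S)-6-methylhept-5-en-1-yn-3-yl 3-methylbut-2-enoate
Product: 19 (1S)-1-(5,8-diacetoxy-1,4-dioxo-1,4-dihydronaphthalen-2-yl)-4-methylpent-3-en-1-yl 3-methylbut-2-enoate, via cobaltacycle 18 (not isolated)
Conditions: 17 (1.3 equiv), CoCl2·6H2O (1.0 equiv), MeCN, 70 °C, Ar
Reagents that add atoms: none
Why: CoCl2 as Lewis acid should open a coordination site on the trivalent-cobalt diacyl 6 (loss of pyridine), the terminal alkyne of 17 then binds and inserts into one Co–acyl bond to make the first C–C bond and the seven-membered acyl(vinyl)cobaltacycle 18, and C–C reductive elimination between the vinyl carbon and the second acyl carbon makes the other bond and releases the quinone from monovalent cobalt. The closest known reaction type is the phthaloylcobalt–alkyne naphthoquinone synthesis, established for benzocyclobutenedione-derived dimethylglyoxime complexes with terminal and oxygen-functionalised alkynes under CoCl2·6H2O promotion. The one ring that closes, the six-membered quinone ring, is formed as a net [4+2] annulation of the four-atom phthaloyl unit with the two alkyne carbons, the ring-closing event being the reductive elimination that contracts the seven-membered metallacycle to the carbocycle. No stereocentre is created, and the propargylic (S) centre is a spectator because its C–O and C–H bonds are not touched under these non-ionising conditions. The step needs chemoselectivity for the alkyne over the two trisubstituted alkenes and the ester groups, which the far higher insertion aptitude of a terminal alkyne at cobalt should secure, while regioselectivity is made irrelevant by the C2v symmetry of the 3,6-diacetoxyphthaloyl unit, since either orientation of insertion gives the same 2-substituted quinone.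

Step 9
Reactants: 19 (1S)-1-(5,8-diacetoxy-1,4-dioxo-1,4-dihydronaphthalen-2-yl)-4-methylpent-3-en-1-yl 3-methylbut-2-enoate
Product: 20 alkannin β,β-dimethylacrylate, (1S)-1-(5,8-dihydroxy-1,4-dioxo-1,4-dihydronaphthalen-2-yl)-4-methylpent-3-en-1-yl 3-methylbut-2-enoate
Conditions: K2CO3 (2.2 equiv), degassed MeOH, 0 °C, 15 min, Ar, dark; then pH 5 buffer
Reagents that add atoms: none
Why: Chemoselective transesterification (methanolysis) should cleave only the two aryl acetates, which are activated acyl donors because the leaving group is a naphtholate peri to a quinone carbonyl, while the hindered, conjugated secondary senecioate reacts far more slowly and the stereocentre is not involved.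

Compound list

1 | 3,4-dichlorocyclobut-3-ene-1,2-dione (squaric acid dichloride) | O=C1C(Cl)=C(Cl)C1=O | starting material
2 | (1E,3E)-buta-1,3-diene-1,4-diyl diacetate | CC(=O)O/C=C/C=C/OC(C)=O | starting material
3 | meso-1,6-dichloro-7,8-dioxobicyclo[4.2.0]oct-3-ene-2,5-diyl diacetate (endo adduct, cis ring fusion, both acetoxy groups cis to the four-membered ring) | O=C1C(=O)[C@@]2(Cl)[C@@H](OC(C)=O)C=C[C@@H](OC(C)=O)[C@@]12Cl | intermediate (not isolated)
4 | 3,6-diacetoxybenzocyclobutene-1,2-dione (7,8-dioxobicyclo[4.2.0]octa-1,3,5-triene-2,5-diyl diacetate) | CC(=O)Oc1ccc(OC(C)=O)c2c1C(=O)C2=O | intermediate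
5 | chlorobis(triphenylphosphine)(3,6-diacetoxyphthaloyl)cobalt (trivalent cobalt, both acyl carbons bound to cobalt in a five-membered ring) | CC(=O)Oc1ccc(OC(C)=O)c2c1C(=O)[Co-2](Cl)([P+](c1ccccc1)(c1ccccc1)c1ccccc1)([P+](c1ccccc1)(c1ccccc1)c1ccccc1)C2=O | intermediate (not isolated)
6 | chloro(dimethylglyoxime)(pyridine)(3,6-diacetoxyphthaloyl)cobalt (octahedral trivalent cobalt, neutral N,N-bound dimethylglyoxime) | CC1=[N+](O)[Co-3]2(Cl)([n+]3ccccc3)(C(=O)c3c(OC(C)=O)ccc(OC(C)=O)c3C2=O)[N+](O)=C1C | intermediate
7 | 4-methylpent-3-enoic acid | CC(C)=CCC(O)=O | starting material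
8 | 1-(1H-imidazol-1-yl)-4-methylpent-3-en-1-one (acyl imidazole) | CC(C)=CCC(=O)n1ccnc1 | intermediate (not isolated)
9 | N-methoxy-N,4-dimethylpent-3-enamide | CC(C)=CCC(=O)N(C)OC | intermediate
10 | ethynyltrimethylsilane | C#C[Si](C)(C)C | starting material
11 | lithium (trimethylsilyl)acetylide | [Li+].[C-]#C[Si](C)(C)C | intermediate (not isolated)
12 | lithium 3-[methoxy(methyl)amino]-6-methyl-1-(trimethylsilyl)hept-5-en-1-yn-3-olate (tetrahedral adduct, racemic) | [Li+].CC(C)=CCC([O-])(C#C[Si](C)(C)C)N(C)OC | intermediate (not isolated)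
13 | 6-methyl-1-(trimethylsilyl)hept-5-en-1-yn-3-one | CC(C)=CCC(=O)C#C[Si](C)(C)C | intermediate
14 | (3S)-6-methyl-1-(trimethylsilyl)hept-5-en-1-yn-3-ol | CC(C)=CC[C@H](O)C#C[Si](C)(C)C | intermediate
15 | (3S)-6-methylhept-5-en-1-yn-3-ol | CC(C)=CC[C@H](O)C#C | intermediate
16 | 3-methylbut-2-enoic acid | CC(C)=CC(O)=O | starting material
17 | (3S)-6-methylhept-5-en-1-yn-3-yl 3-methylbut-2-enoate | CC(C)=CC[C@H](OC(=O)C=C(C)C)C#C | intermediate
18 | seven-membered acyl(vinyl)cobaltacycle with chloride and dimethylglyoxime on cobalt (drawn with cobalt on the substituted vinyl carbon; the other insertion orientation leads to the same quinone) | CC(C)=CC[C@H](OC(=O)C=C(C)C)C1=CC(=O)c2c(OC(C)=O)ccc(OC(C)=O)c2C(=O)[Co-2]13(Cl)[N+](O)=C(C)C(C)=[N+]3O | intermediate (not isolated)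
19 | (1S)-1-(5,8-diacetoxy-1,4-dioxo-1,4-dihydronaphthalen-2-yl)-4-methylpent-3-en-1-yl 3-methylbut-2-enoate | CC(C)=CC[C@H](OC(=O)C=C(C)C)C1=CC(=O)c2c(OC(C)=O)ccc(OC(C)=O)c2C1=O | intermediate
20 | alkannin β,β-dimethylacrylate, (1S)-1-(5,8-dihydroxy-1,4-dioxo-1,4-dihydronaphthalen-2-yl)-4-methylpent-3-en-1-yl 3-methylbut-2-enoate | CC(C)=CC[C@H](OC(=O)C=C(C)C)C1=CC(=O)c2c(O)ccc(O)c2C1=O | target

Total step count: 9
Longest linear sequence: 7 steps (steps 3 to 9, from 4-methylpent-3-enoic acid 7)

Steps most likely to fail

Step 1. The cycloaddition between a tetrasubstituted dienophile and a weakly activated 1,4-disubstituted diene may be sluggish. During aromatisation, loss of acetic acid may also compete with loss of hydrogen chloride, because hydrogen and chlorine are cis in the endo adduct. Fallback: a benzyne route of established type. It does not set out from a numbered compound but from purchased 2-bromo-1,4-dimethoxybenzene (COc1ccc(OC)c(Br)c1), and it comes back to the route at 4. NaNH2 and 1,1-dimethoxyethene in refluxing THF should give, by [2+2] cycloaddition of 3,6-dimethoxybenzyne, 2,5,7,7-tetramethoxybicyclo[4.2.0]octa-1,3,5-triene F1. Dilute aq. HCl in THF should hydrolyse the acetal to 2,5-dimethoxybicyclo[4.2.0]octa-1,3,5-trien-7-one F2. NBS (2.2 equiv) with dibenzoyl peroxide in refluxing PhCF3 should brominate the benzylic α-carbon twice to 8,8-dibromo-2,5-dimethoxybicyclo[4.2.0]octa-1,3,5-trien-7-one F3. Warm aq. H2SO4 should hydrolyse the gem-dibromide to 2,5-dimethoxybicyclo[4.2.0]octa-1,3,5-triene-7,8-dione F4. BBr3 in CH2Cl2 (−78 → 0 °C) should cleave both ethers to 2,5-dihydroxybicyclo[4.2.0]octa-1,3,5-triene-7,8-dione F5, and Ac2O/pyridine should then give 4.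

Step 8. The propargylic ester may ionise or bind to the Lewis acid and cobalt, or the alkyne may oligomerise, so that insertion into the hindered, doubly ortho-substituted metallacycle is outrun. Fallback: the ester is installed after the annulation, so that the alkyne carries only a robust silyl ether. The fallback sets out from 15 and comes back to the route at 19. TBSCl/imidazole in DMF should give tert-butyl(dimethyl){[(3S)-6-methylhept-5-en-1-yn-3-yl]oxy}silane F6. Its annulation with 6 (CoCl2·6H2O, MeCN, 70 °C) should give (S)-2-{1-[tert-butyl(dimethyl)silyloxy]-4-methylpent-3-en-1-yl}-1,4-dioxo-1,4-dihydronaphthalene-5,8-diyl diacetate F7. HF·pyridine in THF should free the carbinol to (S)-2-(1-hydroxy-4-methylpent-3-en-1-yl)-1,4-dioxo-1,4-dihydronaphthalene-5,8-diyl diacetate F8. Steglich esterification with 16 (DCC, DMAP, CH2Cl2) should then give 19.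

Step 9. Chemoselectivity between the aryl acetates and the side-chain ester may be lost (over-cleavage or acyl scrambling), and the product may be exposed to base for too long. Fallback: global hydrolysis and selective re-acylation, which sets out from 19 and comes back to the route at 20. 1 M aq. NaOH under argon at rt, then dilute HCl, should cleave all three esters to alkannin, 5,8-dihydroxy-2-[(1S)-1-hydroxy-4-methylpent-3-en-1-yl]naphthalene-1,4-dione F9. This is the standard hydrolysis of alkannin esters, in which the stereocentre is retained. Esterification with 16 (DCC, DMAP, CH2Cl2, 0 °C) should then acylate only the side-chain hydroxyl, because the two peri hydroxyls are tied up in hydrogen bonds to the quinone carbonyls, and give 20.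

Further compounds

F1 | step 1 | 2,5,7,7-tetramethoxybicyclo[4.2.0]octa-1,3,5-triene | COc1ccc(OC)c2c1CC2(OC)OC
F2 | step 1 | 2,5-dimethoxybicyclo[4.2.0]octa-1,3,5-trien-7-one | COc1ccc(OC)c2c1CC2=O
F3 | step 1 | 8,8-dibromo-2,5-dimethoxybicyclo[4.2.0]octa-1,3,5-trien-7-one | COc1ccc(OC)c2c1C(Br)(Br)C2=O
F4 | step 1 | 2,5-dimethoxybicyclo[4.2.0]octa-1,3,5-triene-7,8-dione | COc1ccc(OC)c2c1C(=O)C2=O
F5 | step 1 | 2,5-dihydroxybicyclo[4.2.0]octa-1,3,5-triene-7,8-dione | Oc1ccc(O)c2c1C(=O)C2=O
F6 | step 8 | tert-butyl(dimethyl){[(3S)-6-methylhept-5-en-1-yn-3-yl]oxy}silane | CC(C)=CC[C@H](O[Si](C)(C)C(C)(C)C)C#C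
F7 | step 8 | (S)-2-{1-[tert-butyl(dimethyl)silyloxy]-4-methylpent-3-en-1-yl}-1,4-dioxo-1,4-dihydronaphthalene-5,8-diyl diacetate | CC(C)=CC[C@H](O[Si](C)(C)C(C)(C)C)C1=CC(=O)c2c(OC(C)=O)ccc(OC(C)=O)c2C1=O
F8 | step 8 | (S)-2-(1-hydroxy-4-methylpent-3-en-1-yl)-1,4-dioxo-1,4-dihydronaphthalene-5,8-diyl diacetate | CC(C)=CC[C@H](O)C1=CC(=O)c2c(OC(C)=O)ccc(OC(C)=O)c2C1=O
F9 | step 9 | alkannin, 5,8-dihydroxy-2-[(1S)-1-hydroxy-4-methylpent-3-en-1-yl]naphthalene-1,4-dione | CC(C)=CC[C@H](O)C1=CC(=O)c2c(O)ccc(O)c2C1=O
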